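## Retrosynthetic overview

1. The target comes from hydrogenolysis of a hepta-O-benzyl precursor that already carries both gallates as tri-O-benzylgalloyl esters, installed on the two aldehyde building blocks, so no late regioselective galloylation is needed.
2. Ring C is the only ring made (rings A and B are bought): O1–C2 closure of a (1S,2S)-1,3-diarylpropane-1,2-diol with inversion at the benzylic carbon; the two ortho phenols of ring A are equivalent.
3. The diol comes from catalyst-controlled transfer hydrogenation of an (S)-α-hydroxy aryl ketone.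
4. Key C2–C3 bond: enantioselective carbene-catalysed cross-acyloin coupling, in which the ring B aldehyde reacts as an acyl anion (Breslow intermediate) with the ring A arylacetaldehyde, joining two carbonyl carbons.
5. Ring A aldehyde from 2,4,6-trihydroxybenzaldehyde (4-O-galloylation, silylation, one-carbon homologation); ring B aldehyde from 4-(benzyloxy)-3-hydroxybenzaldehyde.

Abbreviations: G = 3,4,5-tris(benzyloxy)benzoyl; TBS = tert-butyldimethylsilyl; ArB = 4-(benzyloxy)-3-(G-oxy)phenyl; ArA = 2,6-bis(TBS-oxy)-4-(G-oxy)phenyl; ArA' = 2,6-dihydroxy-4-(G-oxy)phenyl.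

The triazolium precatalyst of step 5 is used as the enantiomer that gives the (S)-ketol 9; this is checked on the first run (Mosher ester).

## Route

Step 1
Reactants: 1 2,4,6-trihydroxybenzaldehyde; 2 3,4,5-tris(benzyloxy)benzoic acid (1.0 equiv)
Product: 3 4-formyl-3,5-dihydroxyphenyl 3,4,5-tris(benzyloxy)benzoate
Conditions: DCC, 4-(dimethylamino)pyridine (10 mol %), THF, 0 °C to rt
Reagents that add atoms: none
Why: The 4-OH (para to the formyl group, not hydrogen-bonded to it, least hindered) is the most acidic and most accessible phenol, so one equivalent of acid under Steglich esterification acylates it selectively.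

Step 2
Reactants: 3 4-formyl-3,5-dihydroxyphenyl 3,4,5-tris(benzyloxy)benzoate
Product: 4 3,5-bis(TBS-oxy)-4-formylphenyl 3,4,5-tris(benzyloxy)benzoate
Conditions: TBSOTf (2.4 equiv), 2,6-lutidine, CH2Cl2, −40 to 0 °C
Reagents that add atoms: tert-butyldimethylsilyl trifluoromethanesulfonate, CC(C)(C)[Si](C)(C)OS(=O)(=O)C(F)(F)F
Why: Silyl ether formation with a silyl triflate and a non-nucleophilic base caps both hydrogen-bonded ortho phenols without attacking the activated aryl ester.

Step 3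
Reactants: 4 3,5-bis(TBS-oxy)-4-formylphenyl 3,4,5-tris(benzyloxy)benzoate
Product: 6 3,5-bis(TBS-oxy)-4-(2-oxoethyl)phenyl 3,4,5-tris(benzyloxy)benzoate, via enol ether 5 (not isolated)
Conditions: Ph3P(CH2OMe)Cl (1.3 equiv), NaN(SiMe3)2 (1.25 equiv), THF, −78 to 0 °C; then 2 M HCl (aq), THF, rt
Reagents that add atoms: (methoxymethyl)triphenylphosphonium chloride, COC[P+](c1ccccc1)(c1ccccc1)c1ccccc1.[Cl-]; water, O
Why: Wittig methoxymethylenation of the aldehyde outpaces ylide attack on the ester at low temperature, and dilute acid hydrolyses the enol ether to the homologous aldehyde while aryl TBS ethers and the gallate survive (Wittig homologation, enol ether hydrolysis).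

Step 4
Reactants: 7 4-(benzyloxy)-3-hydroxybenzaldehyde; 2 3,4,5-tris(benzyloxy)benzoic acid
Product: 8 2-(benzyloxy)-5-formylphenyl 3,4,5-tris(benzyloxy)benzoate
Conditions: DCC, 4-(dimethylamino)pyridine (10 mol %), CH2Cl2, rt
Reagents that add atoms: none
Why: Steglich esterification of the only free phenol fixes the gallate at the future 3'-oxygen, with the benzyl ether marking the future free 4'-OH.

Step 5
Reactants: 6 3,5-bis(TBS-oxy)-4-(2-oxoethyl)phenyl 3,4,5-tris(benzyloxy)benzoate; 8 2-(benzyloxy)-5-formylphenyl 3,4,5-tris(benzyloxy)benzoate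
Product: 9 (2S)-1-ArB-2-hydroxy-3-ArA-propan-1-one
Conditions: 5-[hydroxy(diphenyl)methyl]-2-(pentafluorophenyl)-6,7-dihydro-5H-pyrrolo[2,1-c][1,2,4]triazol-2-ium tetrafluoroborate (15 mol %, enantiomer chosen for the S configuration of 9), i-Pr2NEt (1.0 equiv), THF, 0 °C, aryl aldehyde in 2.5-fold excess, arylacetaldehyde added slowly by syringe pump; then AcOH (1.1 equiv), 0 °C
Reagents that add atoms: none
Why: Proposed new method: the triazolylidene, freed by a full equivalent of the weak hindered amine, adds to the non-enolisable aromatic aldehyde 8 (in excess, the surplus being recovered) to give a Breslow intermediate, an acyl anion at the future C2, which attacks the more electrophilic aliphatic aldehyde 6 (kept dilute by slow addition so that its own acyloin and aldol pathways, second order in 6, are starved) while the catalyst's carbinol OH hydrogen-bonds the acceptor carbonyl and exposes one face, setting the C3 stereocentre as S, and the acetic acid quench protonates carbene and amine at 0 °C so that neither retro-acyloin cleavage nor epimerisation follows on work-up; the closest known chemistry is the chemoselective crossed aromatic–aliphatic acyloin condensation with N-pentafluorophenyl triazolium precatalysts and the highly enantioselective benzoin condensation with this same hydrogen-bond-donor precatalyst, the untested points being the enantioselectivity with an aliphatic acceptor and the tolerance of the aryl gallates.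

Step 6
Reactants: 9 (2S)-1-ArB-2-hydroxy-3-ArA-propan-1-one
Product: 10 (1S,2S)-1-ArB-3-ArA-propane-1,2-diol
Conditions: RuCl[(R,R)-TsNCHPhCHPhNH2](p-cymene) (2 mol %), HCO2H/Et3N (5:2), CH2Cl2, 25 °C; chromatography
Reagents that add atoms: none
Why: Noyori–Ikariya asymmetric transfer hydrogenation of the aryl ketone is catalyst-controlled, the (R,R) catalyst giving the (1S) carbinol, which with the (S)-ketol is the matched syn case (as in the benzoin-to-hydrobenzoin reduction), while any (R)-ketol ends up as the separable anti diol.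

Step 7
Reactants: 10 (1S,2S)-1-ArB-3-ArA-propane-1,2-diol
Product: 11 (1S,2S)-1-ArB-3-ArA'-propane-1,2-diol
Conditions: Bu4NF (2.2 equiv), AcOH (2.4 equiv), THF, 0 °C
Reagents that add atoms: none
Why: Buffered fluoride desilylation cleaves the two aryl silyl ethers quickly, and the acetic acid keeps the phenols protonated so the gallates are not transesterified.

Step 8
Reactants: 11 (1S,2S)-1-ArB-3-ArA'-propane-1,2-diol
Product: 14 (2R,3S)-2-ArB-3,5-dihydroxychroman-7-yl 3,4,5-tris(benzyloxy)benzoate, via cyclic orthoformate 12 (not isolated), via 3-O-formate 13 (not isolated)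
Conditions: HC(OEt)3 (5 equiv), pyridinium p-toluenesulfonate (20 mol %), ClCH2CH2Cl, rt to 60 °C; then MeOH, TsOH·H2O (10 mol %), rt
Reagents that add atoms: none
Why: The syn diol forms a cyclic orthoformate whose acid-induced ionisation gives a 1,3-dioxolan-2-ylium ion that an ortho phenol opens at the benzylic carbon with inversion, setting C2 as R and giving the 2,3-trans chroman as its 3-O-formate, which acid methanolysis removes far faster than the aryl gallates (orthoester-mediated stereospecific cyclisation of a 1,3-diarylpropane-1,2-diol).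

Step 9
Reactants: 14 (2R,3S)-2-ArB-3,5-dihydroxychroman-7-yl 3,4,5-tris(benzyloxy)benzoate
Product: 15 catechin 7,3'-di-O-gallate, (2R,3S)
Conditions: H2 (1 atm), Pd(OH)2 on carbon, THF/MeOH (1:1), AcOH (1 %), rt
Reagents that add atoms: none
Why: Catalytic hydrogenolysis removes the seven benzyl ethers while aryl gallates, the chroman C2–O bond and both stereocentres are untouched, and the slightly acidic medium suppresses 3'-to-4' galloyl migration.

## Compound list

1 | 2,4,6-trihydroxybenzaldehyde | O=Cc1c(O)cc(O)cc1O | starting material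
2 | 3,4,5-tris(benzyloxy)benzoic acid | OC(=O)c1cc(OCc2ccccc2)c(OCc2ccccc2)c(OCc2ccccc2)c1 | starting material
3 | 4-formyl-3,5-dihydroxyphenyl 3,4,5-tris(benzyloxy)benzoate | O=Cc1c(O)cc(OC(=O)c2cc(OCc3ccccc3)c(OCc3ccccc3)c(OCc3ccccc3)c2)cc1O | intermediate
4 | 3,5-bis(tert-butyldimethylsilyloxy)-4-formylphenyl 3,4,5-tris(benzyloxy)benzoate | O=Cc1c(O[Si](C)(C)C(C)(C)C)cc(OC(=O)c2cc(OCc3ccccc3)c(OCc3ccccc3)c(OCc3ccccc3)c2)cc1O[Si](C)(C)C(C)(C)C | intermediate
5 | 3,5-bis(tert-butyldimethylsilyloxy)-4-(2-methoxyethenyl)phenyl 3,4,5-tris(benzyloxy)benzoate (E/Z mixture) | COC=Cc1c(O[Si](C)(C)C(C)(C)C)cc(OC(=O)c2cc(OCc3ccccc3)c(OCc3ccccc3)c(OCc3ccccc3)c2)cc1O[Si](C)(C)C(C)(C)C | intermediate (not isolated)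
6 | 3,5-bis(tert-butyldimethylsilyloxy)-4-(2-oxoethyl)phenyl 3,4,5-tris(benzyloxy)benzoate | O=CCc1c(O[Si](C)(C)C(C)(C)C)cc(OC(=O)c2cc(OCc3ccccc3)c(OCc3ccccc3)c(OCc3ccccc3)c2)cc1O[Si](C)(C)C(C)(C)C | intermediate
7 | 4-(benzyloxy)-3-hydroxybenzaldehyde | O=Cc1ccc(OCc2ccccc2)c(O)c1 | starting material
8 | 2-(benzyloxy)-5-formylphenyl 3,4,5-tris(benzyloxy)benzoate | O=Cc1ccc(OCc2ccccc2)c(OC(=O)c2cc(OCc3ccccc3)c(OCc3ccccc3)c(OCc3ccccc3)c2)c1 | intermediate
9 | (2S)-1-ArB-2-hydroxy-3-ArA-propan-1-one (the (S)-ketol) | O=C(c1ccc(OCc2ccccc2)c(OC(=O)c2cc(OCc3ccccc3)c(OCc3ccccc3)c(OCc3ccccc3)c2)c1)[C@@H](O)Cc1c(O[Si](C)(C)C(C)(C)C)cc(OC(=O)c2cc(OCc3ccccc3)c(OCc3ccccc3)c(OCc3ccccc3)c2)cc1O[Si](C)(C)C(C)(C)C | intermediate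
10 | (1S,2S)-1-ArB-3-ArA-propane-1,2-diol (syn diol) | O[C@@H](c1ccc(OCc2ccccc2)c(OC(=O)c2cc(OCc3ccccc3)c(OCc3ccccc3)c(OCc3ccccc3)c2)c1)[C@@H](O)Cc1c(O[Si](C)(C)C(C)(C)C)cc(OC(=O)c2cc(OCc3ccccc3)c(OCc3ccccc3)c(OCc3ccccc3)c2)cc1O[Si](C)(C)C(C)(C)C | intermediate
11 | (1S,2S)-1-ArB-3-ArA'-propane-1,2-diol (syn diol, both ortho phenols free) | O[C@@H](c1ccc(OCc2ccccc2)c(OC(=O)c2cc(OCc3ccccc3)c(OCc3ccccc3)c(OCc3ccccc3)c2)c1)[C@@H](O)Cc1c(O)cc(OC(=O)c2cc(OCc3ccccc3)c(OCc3ccccc3)c(OCc3ccccc3)c2)cc1O | intermediate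
12 | (4S,5S)-2-ethoxy-4-ArB-5-(ArA'-methyl)-1,3-dioxolane (cyclic orthoformate, epimers at the orthoester carbon) | CCOC1O[C@@H](c2ccc(OCc3ccccc3)c(OC(=O)c3cc(OCc4ccccc4)c(OCc4ccccc4)c(OCc4ccccc4)c3)c2)[C@@H](O1)Cc1c(O)cc(OC(=O)c2cc(OCc3ccccc3)c(OCc3ccccc3)c(OCc3ccccc3)c2)cc1O | intermediate (not isolated)
13 | (2R,3S)-2-ArB-3-(formyloxy)-5-hydroxychroman-7-yl 3,4,5-tris(benzyloxy)benzoate | O=C(Oc1cc(O)c2c(c1)O[C@H](c1ccc(OCc3ccccc3)c(OC(=O)c3cc(OCc4ccccc4)c(OCc4ccccc4)c(OCc4ccccc4)c3)c1)[C@@H](OC=O)C2)c1cc(OCc2ccccc2)c(OCc2ccccc2)c(OCc2ccccc2)c1 | intermediate (not isolated)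
14 | (2R,3S)-2-ArB-3,5-dihydroxychroman-7-yl 3,4,5-tris(benzyloxy)benzoate (hepta-O-benzyl catechin 7,3'-digallate) | O=C(Oc1cc(O)c2c(c1)O[C@H](c1ccc(OCc3ccccc3)c(OC(=O)c3cc(OCc4ccccc4)c(OCc4ccccc4)c(OCc4ccccc4)c3)c1)[C@@H](O)C2)c1cc(OCc2ccccc2)c(OCc2ccccc2)c(OCc2ccccc2)c1 | intermediate
15 | catechin 7,3'-di-O-gallate, (2R,3S) | O=C(Oc1cc(O)c2c(c1)O[C@H](c1ccc(O)c(OC(=O)c3cc(O)c(O)c(O)c3)c1)[C@@H](O)C2)c1cc(O)c(O)c(O)c1 | target

## Step count

Total steps: 9. Longest linear sequence: 8 (steps 1, 2, 3, 5, 6, 7, 8, 9).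

## Steps most likely to fail, with fallbacks

**Step 5 (key coupling).** Three things can go wrong:
- The Breslow intermediate of 6 may add to 8 instead (reversed roles), or 6 may self-couple.
- The enantioselectivity with an aliphatic acceptor may be modest.
- The carbene may shuttle a galloyl group onto the new carbinol.

The fallback sets out from 6 and 8 and comes back at 10. The coupling is run in the kinetically easier sense with the achiral 2-(pentafluorophenyl)-5,6,7,8-tetrahydro[1,2,4]triazolo[4,3-a]pyridin-2-ium tetrafluoroborate and i-Pr2NEt, so that the acyl anion of the aliphatic aldehyde 6 adds to 8. This gives the regioisomeric racemic ketol 1-ArB-1-hydroxy-3-ArA-propan-2-one F1. Catalytic Et3N then moves the carbonyl into conjugation with ring B by enediol (α-ketol) transposition, giving the racemic ketol rac-1-ArB-2-hydroxy-3-ArA-propan-1-one F2. The transfer hydrogenation of step 6 then sorts the enantiomers: the (S)-ketol gives syn diol 10, and the (R)-ketol gives the anti diol (1S,2R)-1-ArB-3-ArA-propane-1,2-diol F3, which is removed by chromatography.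

**Step 3 (homologation).** The aldehyde is flanked by two silyloxy groups, and the para gallate is an activated aryl ester that a basic ylide may attack.

The fallback sets out from 4 and comes back at 6. Non-basic methylenation with Zn, CH2Br2 and TiCl4 in THF leaves esters alone and gives the styrene 3,5-bis(TBS-oxy)-4-ethenylphenyl 3,4,5-tris(benzyloxy)benzoate F4. Hydroboration with 9-BBN followed by NaBO3·4H2O gives the primary alcohol 3,5-bis(TBS-oxy)-4-(2-hydroxyethyl)phenyl 3,4,5-tris(benzyloxy)benzoate F5. Dess–Martin periodinane with NaHCO3 then gives aldehyde 6.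

**Step 8 (ring C closure).** Partial ionisation to a free benzylic cation would erode the inversion and give some 2,3-cis product, and removal of the formate must not touch the gallates.

The fallback sets out from 11 and comes back at 14. An intramolecular Mitsunobu etherification (PPh3, diisopropyl azodicarboxylate, THF, 0 °C) lets the phenol displace the activated benzylic hydroxyl with inversion under neutral conditions. This closes ring C directly to 14 with the 3-OH free and makes no new compound (F0).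

## Further compounds

F1 | step 5 | rac-1-ArB-1-hydroxy-3-ArA-propan-2-one | OC(c1ccc(OCc2ccccc2)c(OC(=O)c2cc(OCc3ccccc3)c(OCc3ccccc3)c(OCc3ccccc3)c2)c1)C(=O)Cc1c(O[Si](C)(C)C(C)(C)C)cc(OC(=O)c2cc(OCc3ccccc3)c(OCc3ccccc3)c(OCc3ccccc3)c2)cc1O[Si](C)(C)C(C)(C)C
F2 | step 5 | rac-1-ArB-2-hydroxy-3-ArA-propan-1-one | O=C(c1ccc(OCc2ccccc2)c(OC(=O)c2cc(OCc3ccccc3)c(OCc3ccccc3)c(OCc3ccccc3)c2)c1)C(O)Cc1c(O[Si](C)(C)C(C)(C)C)cc(OC(=O)c2cc(OCc3ccccc3)c(OCc3ccccc3)c(OCc3ccccc3)c2)cc1O[Si](C)(C)C(C)(C)C
F3 | step 5 | (1S,2R)-1-ArB-3-ArA-propane-1,2-diol (anti diol) | O[C@@H](c1ccc(OCc2ccccc2)c(OC(=O)c2cc(OCc3ccccc3)c(OCc3ccccc3)c(OCc3ccccc3)c2)c1)[C@H](O)Cc1c(O[Si](C)(C)C(C)(C)C)cc(OC(=O)c2cc(OCc3ccccc3)c(OCc3ccccc3)c(OCc3ccccc3)c2)cc1O[Si](C)(C)C(C)(C)C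
F4 | step 3 | 3,5-bis(tert-butyldimethylsilyloxy)-4-ethenylphenyl 3,4,5-tris(benzyloxy)benzoate | C=Cc1c(O[Si](C)(C)C(C)(C)C)cc(OC(=O)c2cc(OCc3ccccc3)c(OCc3ccccc3)c(OCc3ccccc3)c2)cc1O[Si](C)(C)C(C)(C)C
F5 | step 3 | 3,5-bis(tert-butyldimethylsilyloxy)-4-(2-hydroxyethyl)phenyl 3,4,5-tris(benzyloxy)benzoate | OCCc1c(O[Si](C)(C)C(C)(C)C)cc(OC(=O)c2cc(OCc3ccccc3)c(OCc3ccccc3)c(OCc3ccccc3)c2)cc1O[Si](C)(C)C(C)(C)C
F0 | step 8 | none | none
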